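**Strategy.** Ring C is cut across C3–C4 and O1–C8a into two three-atom pieces: C4–C4a–C8a, a 2-fluorobenzoyl Weinreb amide that already carries the C6 dienyl chain, and O1–C2–C3, a β-oxido alkyllithium in which C2 is already (S). In one flask the carbanion acylates C4; the adduct keeps C4 masked while lithiation at C8 expels fluoride from C8a, and the C2 alkoxide closes onto the resulting C8–C8a aryne. The step exploits the ortho pair C4a/C8a of ring A and its free C8–H (flanked by F and the C7 oxygen), fixes 6- over 8-substitution through the position of fluorine, and never breaks a bond at C2.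

Key step: step 7

Remark: atoms are numbered as in the flavanone (O1, C2, C3, C4, C4a, C5–C8, C8a; primed numbers for the side chain); compounds 1, 4 and 8 are taken as catalogue compounds; LiTMP and lithium naphthalenide are used as separately prepared, titrated THF solutions.

**Route**

Step 1
Reactants: 1 5-fluorobenzene-1,3-diol
Product: 2 5-fluoro-2-iodobenzene-1,3-diol
Conditions: I2 (1.05 equiv), NaHCO3 (1.1 equiv), H2O, 0 °C to rt
Reagents that add atoms: iodine, II
Why: Electrophilic aromatic iodination should take place at the carbon flanked by both hydroxyls and para to fluorine, as in the aqueous bicarbonate iodination of resorcinol itself, because the two carbons next to fluorine are inductively deactivated; no stereocenter is formed.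

Step 2
Reactants: 2 5-fluoro-2-iodobenzene-1,3-diol
Product: 3 5-fluoro-2-iodo-1,3-bis(methoxymethoxy)benzene
Conditions: MOMCl (2.6 equiv), i-Pr2NEt (3 equiv), CH2Cl2, 0 °C to rt
Reagents that add atoms: chloromethyl methyl ether, COCCl
Why: Base-mediated O-alkylation (MOM ether formation) of both phenols should proceed cleanly and installs the coordinating groups that later guide the two ring lithiations.

Step 3
Reactants: 3 5-fluoro-2-iodo-1,3-bis(methoxymethoxy)benzene; 4 (3S)-3,7-dimethylocta-1,6-diene ((S)-β-citronellene, 2 equiv)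
Product: 5 2-[(1E,3S)-3,7-dimethylocta-1,6-dien-1-yl]-5-fluoro-1,3-bis(methoxymethoxy)benzene
Conditions: Pd(OAc)2 (5 mol %), P(o-tol)3 (10 mol %), Ag2CO3 (1.0 equiv), DMF, 80 °C
Reagents that add atoms: none
Why: Mizoroki–Heck reaction in which the arylpalladium iodide adds to the unsubstituted terminus of the monosubstituted alkene (the trisubstituted alkene is inert), syn β-hydride elimination towards the benzylic carbon should give the E styrene, the silver salt limits hydride re-addition and double-bond migration, and the allylic (S) center of 4 is carried through unchanged.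

Step 4
Reactants: 5 2-[(1E,3S)-3,7-dimethylocta-1,6-dien-1-yl]-5-fluoro-1,3-bis(methoxymethoxy)benzene
Product: 7 3-[(1E,3S)-3,7-dimethylocta-1,6-dien-1-yl]-6-fluoro-N-methoxy-2,4-bis(methoxymethoxy)-N-methylbenzamide, via aryllithium 6 (not isolated)
Conditions: LiTMP (1.3 equiv), THF, −78 °C, 1 h; then ClC(O)N(OMe)Me (1.6 equiv), −78 °C; aq. NH4Cl
Reagents that add atoms: N-methoxy-N-methylcarbamoyl chloride, CON(C)C(Cl)=O
Why: Directed ortho-metalation at one of the two equivalent ring C–H bonds, each flanked by fluorine (acidifying) and a MOM ether (coordinating), with a lithium amide that spares the styrene from carbolithiation and at a temperature that prevents LiF loss, followed by acylation of the aryllithium to the Weinreb amide.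

Step 5
Reactants: 8 2-chloro-1-(4-hydroxyphenyl)ethan-1-one
Product: 9 2-chloro-1-[4-(methoxymethoxy)phenyl]ethan-1-one
Conditions: MOMCl (1.3 equiv), i-Pr2NEt (1.5 equiv), CH2Cl2, 0 °C to rt
Reagents that add atoms: chloromethyl methyl ether, COCCl
Why: MOM ether formation at the phenol should outrun any alkylation by the α-chloro ketone, because MOMCl is by far the more reactive electrophile.

Step 6
Reactants: 9 2-chloro-1-[4-(methoxymethoxy)phenyl]ethan-1-one
Product: 10 (1R)-2-chloro-1-[4-(methoxymethoxy)phenyl]ethan-1-ol
Conditions: (R)-2-methyl-CBS-oxazaborolidine [(3aR)-1-methyl-3,3-diphenyltetrahydro-1H,3H-pyrrolo[1,2-c][1,3,2]oxazaborole] (10 mol %), BH3·SMe2 (0.7 equiv), THF, 0 °C; then MeOH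
Reagents that add atoms: none
Why: Corey–Bakshi–Shibata reduction in which the (R)-oxazaborolidine–borane complex binds the ketone with the aryl group as the large substituent and delivers hydride to one face, which should set the carbinol center as (R) (the spatial arrangement that becomes C2 (S) of the target).

Step 7
Reactants: 10 (1R)-2-chloro-1-[4-(methoxymethoxy)phenyl]ethan-1-ol (1.15 equiv); 7 3-[(1E,3S)-3,7-dimethylocta-1,6-dien-1-yl]-6-fluoro-N-methoxy-2,4-bis(methoxymethoxy)-N-methylbenzamide (1.0 equiv)
Product: 15 (2S)-6-[(1E,3S)-3,7-dimethylocta-1,6-dien-1-yl]-5,7-bis(methoxymethoxy)-2-[4-(methoxymethoxy)phenyl]-2,3-dihydro-4H-chromen-4-one, via β-oxido alkyllithium 11 (not isolated), via tetrahedral adduct 12 (not isolated), via aryne 13 (not isolated), via cyclized aryllithium 14 (not isolated)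
Conditions: 10, n-BuLi (1.15 equiv), THF, −78 °C; lithium naphthalenide (2.3 equiv), −78 °C, 20 min; then 7, −78 °C, 1 h; then LiTMP (1.5 equiv), −78 to −20 °C; AcOH, −78 °C, then H2O
Reagents that add atoms: none
Why: n-BuLi deprotonates 10 and lithium naphthalenide converts C–Cl into C–Li by two single-electron transfers (reductive lithiation of a chlorohydrin alkoxide), and the carbanion of 11 adds to the Weinreb amide 7 to forge C3–C4 as the chelated adduct 12, which keeps C4 masked so that no β-alkoxy ketone is exposed to base (no retro-aldol, enolization or second addition). LiTMP then removes the only ring A proton, C8–H, which is flanked by the C8a fluorine and the C7 MOM ether; on warming LiF is lost, and the C2 alkoxide adds to C8a of the C8–C8a aryne 13 to forge O1–C8a, giving aryllithium 14, which is protonated at C8 on quench while the adduct collapses to the C4 ketone. The closest known reaction types are the Weinreb ketone synthesis with an alkyllithium and the intramolecular capture of an aryne, made from an ortho-lithiated fluoroarene, by a tethered lithium alkoxide. Ring C closes in a 6-exo-dig addition of O1 to the in-plane π bond of the aryne, and ring A is only rearomatized, not built. No stereocenter is created: C2 comes from 10 with its C–O bond untouched (the descriptor changes from R to S only because CH2Cl outranks aryl whereas the C3 methylene does not), the hemiaminal carbon of 12 is lost on collapse, and C3′ is remote. The step needs carbonyl addition of 11 to outrun ortho-deprotonation of 7 (secured by −78 °C, the absence of amine additives and the strongly electrophilic amide) and needs O1 to enter at C8a and H at C8, which is secured by the tether (a six-membered ring is possible only through C8a) and reinforced by the C7 oxygen, whose inductive effect places the developing carbanion at C8 next to it.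

Step 8
Reactants: 15 (2S)-6-[(1E,3S)-3,7-dimethylocta-1,6-dien-1-yl]-5,7-bis(methoxymethoxy)-2-[4-(methoxymethoxy)phenyl]-2,3-dihydro-4H-chromen-4-one
Product: 17 (2S)-6-[(1E,3S)-3,7-dimethylocta-1,6-dien-1-yl]-5,7-dihydroxy-2-(4-hydroxyphenyl)-2,3-dihydro-4H-chromen-4-one, via tris(trimethylsilyl) ether 16 (not isolated)
Conditions: TMSOTf (6 equiv), 2,2′-bipyridyl (9 equiv), CH2Cl2, 0 °C to rt; then H2O, rt
Reagents that add atoms: none
Why: Silyl triflate–bipyridyl cleavage of aryl MOM ethers to aryl trimethylsilyl ethers that water hydrolyses, chosen because the buffered medium exposes neither the acid-sensitive electron-rich styrene and trisubstituted alkene to free acid nor the flavanone C2 center to base (ring opening to the chalcone would racemize it).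

**Compound list**

1 | 5-fluorobenzene-1,3-diol | Oc1cc(O)cc(F)c1 | starting material
2 | 5-fluoro-2-iodobenzene-1,3-diol | Oc1cc(F)cc(O)c1I | intermediate
3 | 5-fluoro-2-iodo-1,3-bis(methoxymethoxy)benzene | COCOc1cc(F)cc(OCOC)c1I | intermediate
4 | (3S)-3,7-dimethylocta-1,6-diene | CC(C)=CCC[C@H](C)C=C | starting material
5 | 2-[(1E,3S)-3,7-dimethylocta-1,6-dien-1-yl]-5-fluoro-1,3-bis(methoxymethoxy)benzene | CC(C)=CCC[C@H](C)/C=C/c1c(OCOC)cc(F)cc1OCOC | intermediate
6 | {3-[(1E,3S)-3,7-dimethylocta-1,6-dien-1-yl]-6-fluoro-2,4-bis(methoxymethoxy)phenyl}lithium | CC(C)=CCC[C@H](C)/C=C/c1c(OCOC)cc(F)c([Li])c1OCOC | intermediate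
7 | 3-[(1E,3S)-3,7-dimethylocta-1,6-dien-1-yl]-6-fluoro-N-methoxy-2,4-bis(methoxymethoxy)-N-methylbenzamide | CC(C)=CCC[C@H](C)/C=C/c1c(OCOC)cc(F)c(C(=O)N(C)OC)c1OCOC | intermediate
8 | 2-chloro-1-(4-hydroxyphenyl)ethan-1-one | O=C(CCl)c1ccc(O)cc1 | starting material
9 | 2-chloro-1-[4-(methoxymethoxy)phenyl]ethan-1-one | O=C(CCl)c1ccc(OCOC)cc1 | intermediate
10 | (1R)-2-chloro-1-[4-(methoxymethoxy)phenyl]ethan-1-ol | ClC[C@@H](c1ccc(OCOC)cc1)O | intermediate
11 | lithium (1S)-2-lithio-1-[4-(methoxymethoxy)phenyl]ethan-1-olate | [Li]C[C@@H](c1ccc(OCOC)cc1)O[Li] | intermediate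
12 | dilithium (3S)-1-{3-[(1E,3S)-3,7-dimethylocta-1,6-dien-1-yl]-6-fluoro-2,4-bis(methoxymethoxy)phenyl}-1-[methoxy(methyl)amino]-3-[4-(methoxymethoxy)phenyl]propane-1,3-diolate (both C1 epimers) | CC(C)=CCC[C@H](C)/C=C/c1c(OCOC)cc(F)c(C(O[Li])(N(C)OC)C[C@@H](c2ccc(OCOC)cc2)O[Li])c1OCOC | intermediate
13 | C8–C8a aryne formed from 12 by loss of HF (flavanone numbering) | CC(C)=CCC[C@H](C)/C=C/C1=C(OCOC)C#CC(C(O[Li])(N(C)OC)C[C@@H](c2ccc(OCOC)cc2)O[Li])=C1OCOC | intermediate
14 | (2S)-8-lithio-4-(lithiooxy)-4-[methoxy(methyl)amino]-6-[(1E,3S)-3,7-dimethylocta-1,6-dien-1-yl]-5,7-bis(methoxymethoxy)-2-[4-(methoxymethoxy)phenyl]chromane | CC(C)=CCC[C@H](C)/C=C/c1c(OCOC)c([Li])c2c(c1OCOC)C(O[Li])(N(C)OC)C[C@@H](c1ccc(OCOC)cc1)O2 | intermediate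
15 | (2S)-6-[(1E,3S)-3,7-dimethylocta-1,6-dien-1-yl]-5,7-bis(methoxymethoxy)-2-[4-(methoxymethoxy)phenyl]-2,3-dihydro-4H-chromen-4-one | CC(C)=CCC[C@H](C)/C=C/c1c(OCOC)cc2c(c1OCOC)C(=O)C[C@@H](c1ccc(OCOC)cc1)O2 | intermediate
16 | (2S)-6-[(1E,3S)-3,7-dimethylocta-1,6-dien-1-yl]-5,7-bis(trimethylsilyloxy)-2-[4-(trimethylsilyloxy)phenyl]-2,3-dihydro-4H-chromen-4-one | CC(C)=CCC[C@H](C)/C=C/c1c(O[Si](C)(C)C)cc2c(c1O[Si](C)(C)C)C(=O)C[C@@H](c1ccc(O[Si](C)(C)C)cc1)O2 | intermediate
17 | (2S)-6-[(1E,3S)-3,7-dimethylocta-1,6-dien-1-yl]-5,7-dihydroxy-2-(4-hydroxyphenyl)-2,3-dihydro-4H-chromen-4-one | CC(C)=CCC[C@H](C)/C=C/c1c(O)cc2c(c1O)C(=O)C[C@@H](c1ccc(O)cc1)O2 | target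

**Step count.** Total: 8 steps. Longest linear sequence: 6 steps (steps 1, 2, 3, 4, 7, 8).

**Steps most likely to fail**

1. Step 7. The β-oxido alkyllithium may eliminate to the styrene before it is acylated, or may deprotonate C8–H of the hindered amide instead of adding to it, so that the aryne later forms without its tethered alkoxide. The fallback reverses the polarity at C4 and sets out from 5 and 10, returning at 15. Compound 5 is lithiated as in step 4, transmetalated with MgBr2·OEt2 and treated with 2-chloro-1,3-dithiane, which should give 2-{3-[(1E,3S)-3,7-dimethylocta-1,6-dien-1-yl]-6-fluoro-2,4-bis(methoxymethoxy)phenyl}-1,3-dithiane F1. Compound 10 is closed with K2CO3 in MeOH to (2R)-2-[4-(methoxymethoxy)phenyl]oxirane F2. n-BuLi (THF, −30 °C) deprotonates the dithiane carbon of F1, and the anion opens F2 at its CH2 terminus (C3–C4 bond). In the same flask LiTMP (−78 to −20 °C) generates the C8–C8a aryne, which the alkoxide captures (O1–C8a bond) to give the spiro dithiane F3. MeI and CaCO3 in aqueous MeCN then unmask the C4 ketone and give 15.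

2. Step 3. β-Hydride elimination towards C3′, or palladium hydride re-addition, would move the double bond out of conjugation and erase the side-chain stereocenter, and the doubly ortho-substituted iodide may insert the unactivated alkene slowly. The fallback sets out from 3 and returns at 5. (S)-Citronellal is condensed with tosylhydrazine in MeOH to (S)-citronellal N-tosylhydrazone F4. F4 is coupled with 3 under N-tosylhydrazone cross-coupling conditions (Barluenga–Valdés reaction: Pd2(dba)3, XPhos [2-dicyclohexylphosphino-2′,4′,6′-triisopropylbiphenyl], LiOt-Bu, dioxane, 90 °C). The palladium carbene inserts the aryl group at C1′, and β-hydride elimination can then occur only towards C2′, so the E styrene 5 should form with no regiochemical ambiguity.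

3. Step 1. Iodination may occur next to fluorine or run on to a di-iodide. The fallback sets out from 1 and returns at 3. Compound 1 is protected first (MOMCl, i-Pr2NEt) as 1-fluoro-3,5-bis(methoxymethoxy)benzene F5. Directed ortho-metalation with n-BuLi in Et2O at −78 to −40 °C, guided by coordination to both MOM ethers, followed by an I2 quench, should place iodine between the two oxygens and give 3.

**Further compounds**

F1 | step 7 | 2-{3-[(1E,3S)-3,7-dimethylocta-1,6-dien-1-yl]-6-fluoro-2,4-bis(methoxymethoxy)phenyl}-1,3-dithiane | CC(C)=CCC[C@H](C)/C=C/c1c(OCOC)cc(F)c(C2SCCCS2)c1OCOC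
F2 | step 7 | (2R)-2-[4-(methoxymethoxy)phenyl]oxirane | C1[C@@H](c2ccc(OCOC)cc2)O1
F3 | step 7 | (2S)-6-[(1E,3S)-3,7-dimethylocta-1,6-dien-1-yl]-5,7-bis(methoxymethoxy)-2-[4-(methoxymethoxy)phenyl]spiro[chromane-4,2′-[1,3]dithiane] | CC(C)=CCC[C@H](C)/C=C/c1c(OCOC)cc2c(c1OCOC)C1(SCCCS1)C[C@@H](c1ccc(OCOC)cc1)O2
F4 | step 3 | N′-[(3S)-3,7-dimethyloct-6-en-1-ylidene]-4-methylbenzenesulfonohydrazide | CC(C)=CCC[C@H](C)CC=NNS(=O)(=O)c1ccc(C)cc1
F5 | step 1 | 1-fluoro-3,5-bis(methoxymethoxy)benzene | COCOc1cc(F)cc(OCOC)c1
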